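**Retrosynthetic overview**
1. Feature used: ring B is oxygenated at B1, B3 and B5 in the 1,3,5-pattern of a polyketide. It carries the ether oxygens to rings C and D at B4 and B6 and its only hydrogen at B2. Rings C and D are alike, so the core without ring A is bisected by a plane through B2 and B5, and B4/B6 and B1/B3 are pairwise equivalent.
2. Key disconnection: cutting B4–B5 and B1–B2 splits ring B into a three-carbon aryloxymalonyl unit (B5, B6, B1) and a 4-aryloxyacetoacetate unit (B4, B3, B2, with the ester carbon on B2). Both aryl ethers then come from SN2 alkylations of one phenol.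
3. Repair built in: the malonate methine is far more acidic than the γ-position of an acetoacetate enolate, so a metal dianion would be lost to proton transfer. The dianion is therefore used as its neutral 1,3-bis(silyloxy)diene, one malonate ester is used as its acid chloride, and methoxide closes the ring in the same flask.
4. The ester on B2 differentiates the hydroxyls (B5 and B3 are methylated, the chelated B1–OH stays free) and is then removed. Ring A is grown on the B1 oxygen by the same alkylation/[3+3] Claisen sequence with methyl malonyl chloride.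
5. Ring order: C and D arrive with the phenol, B closes in step 6, A closes in step 11. Decarboxylation and cleavage of eight methyl ethers finish the synthesis.

Key step: step 6

Remark: ring B is labelled B1 (O to ring A), B2 (H), B3 (OH), B4 (O to ring C), B5 (OH), B6 (O to ring D).
Remark: the target has no stereocentre. The methine centres of the open-chain intermediates are racemic and labile, and the dienes are used as E/Z mixtures, so no SMILES carries a stereodescriptor.

**Step 1**
Reactants: 1 3,4,5-trimethoxyphenol; 2 dimethyl bromomalonate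
Product: 3 dimethyl 2-(3,4,5-trimethoxyphenoxy)malonate
Conditions: K2CO3, acetone, reflux
Reagents that add atoms: none
Why: Williamson-type SN2 displacement of the doubly carbonyl-activated bromide by the phenoxide is the standard entry to aryloxymalonates, and the weak base leaves the esters intact.

**Step 2**
Reactants: 1 3,4,5-trimethoxyphenol; 4 methyl 4-chloroacetoacetate
Product: 5 methyl 3-oxo-4-(3,4,5-trimethoxyphenoxy)butanoate
Conditions: NaH (2.2 equiv), THF, 0 °C → reflux; then 1 M HCl, 0 °C
Reagents that add atoms: none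
Why: Williamson ether synthesis in which the second equivalent of NaH holds the acidic C2–H as its enolate, so the phenoxide attacks only the primary C–Cl bond.

**Step 3**
Reactants: 3 dimethyl 2-(3,4,5-trimethoxyphenoxy)malonate
Product: 6 3-methoxy-3-oxo-2-(3,4,5-trimethoxyphenoxy)propanoic acid
Conditions: KOH (1.0 equiv), MeOH, 0 °C → rt; then cold 1 M HCl
Reagents that add atoms: potassium hydroxide, [K+].[OH-]
Why: Malonate half-saponification stops after one ester because the carboxylate formed deactivates the second ester, and cold acidification avoids decarboxylation of the half acid.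

**Step 4**
Reactants: 6 3-methoxy-3-oxo-2-(3,4,5-trimethoxyphenoxy)propanoic acid
Product: 7 methyl 3-chloro-3-oxo-2-(3,4,5-trimethoxyphenoxy)propanoate
Conditions: (COCl)2 (1.2 equiv), cat. DMF, CH2Cl2, 0 °C → rt; evaporate, use crude at once
Reagents that add atoms: oxalyl chloride, O=C(Cl)C(=O)Cl
Why: Acid chloride formation through the catalytic Vilsmeier-type chloroiminium salt runs below the decarboxylation threshold of the half acid, and no Lewis acid is present that could trigger Friedel–Crafts closure onto the electron-rich ring.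

**Step 5**
Reactants: 5 methyl 3-oxo-4-(3,4,5-trimethoxyphenoxy)butanoate
Product: 9 1-methoxy-1,3-bis(trimethylsilyloxy)-4-(3,4,5-trimethoxyphenoxy)buta-1,3-diene, via mono(silyl enol ether) 8 (not isolated)
Conditions: Me3SiOTf (2.3 equiv), Et3N (3 equiv), Et2O, 0 °C → rt; pentane extraction, evaporation of all amine in vacuo
Reagents that add atoms: trimethylsilyl trifluoromethanesulfonate, C[Si](C)(C)OS(=O)(=O)C(F)(F)F
Why: Soft enolisation with silyl triflate and amine silylates the ketone oxygen first and then the ester carbonyl with loss of the γ-proton, which the aryloxy group acidifies, giving the neutral equivalent of the acetoacetate dianion.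

**Step 6**
Reactants: 7 methyl 3-chloro-3-oxo-2-(3,4,5-trimethoxyphenoxy)propanoate; 9 1-methoxy-1,3-bis(trimethylsilyloxy)-4-(3,4,5-trimethoxyphenoxy)buta-1,3-diene
Product: 11 methyl 2,4,6-trihydroxy-3,5-bis(3,4,5-trimethoxyphenoxy)benzoate, via diketo diester 10 (not isolated)
Conditions: CH2Cl2, −78 → 20 °C; then NaOMe (6 equiv), MeOH, 0 °C → reflux; 1 M HCl
Reagents that add atoms: none
Why: Carbon C4 of diene 9, which carries the largest HOMO coefficient just as in the metal dianion, attacks the acid chloride of 7 in a Mukaiyama-type C-acylation with loss of Me3SiCl and so forms B4–B5 (diketo diester 10); as the medium holds no strong base, the acidic malonyl methine cannot quench the nucleophile. Methoxide then removes the remaining silyl group and equilibrates the enolates of 10, the C2 carbanion of the β-keto ester terminus adds to the surviving malonyl ester in a Dieckmann-type Claisen closure (6-(enolexo)-exo-trig, forms B1–B2 and ring B), and loss of methoxide followed by enolisation gives the phloroglucinol as its sodium salt. The closest known reactions are the γ-acylation of 1,3-bis(silyloxy)buta-1,3-dienes by acid chlorides, malonic half-ester chlorides included, which gives 3,5-dioxopimelates, and the polyketide-type Claisen cyclisation of 3,5-dioxo esters that underlies the classical malonate route to phloroglucinol carboxylates. No stereocentre is created, because the two racemic methine carbons of 10 become the sp2 centres B4 and B6. The step needs carbon- rather than oxygen-acylation and the right ring: enol esters and the 4-hydroxy-2-pyranones that O-closure would give are reopened by methoxide, closure of the aryloxy-bearing malonyl carbon onto the other ester gives a quaternary trione that cannot enolise and reverts by retro-Claisen cleavage, 10 offers no aldol closure to a common ring, and the aromatic tris-phenoxide is the only irreversible sink. As both aryloxy groups are identical, it does not matter which of them ends at B4 or B6.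

**Step 7**
Reactants: 11 methyl 2,4,6-trihydroxy-3,5-bis(3,4,5-trimethoxyphenoxy)benzoate
Product: 12 methyl 2-hydroxy-4,6-dimethoxy-3,5-bis(3,4,5-trimethoxyphenoxy)benzoate
Conditions: Me2SO4 (2.1 equiv), K2CO3 (2.2 equiv), acetone, reflux
Reagents that add atoms: dimethyl sulfate, COS(=O)(=O)OC
Why: In this chelation-controlled Williamson O-methylation the para hydroxyl (B5) and then one ortho hydroxyl react, while the last ortho hydroxyl is locked in a strong hydrogen bond to the ester carbonyl, and the mirror plane makes either ortho site lead to the same compound.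

**Step 8**
Reactants: 12 methyl 2-hydroxy-4,6-dimethoxy-3,5-bis(3,4,5-trimethoxyphenoxy)benzoate
Product: 14 3,5-dimethoxy-2,4-bis(3,4,5-trimethoxyphenoxy)phenol, via salicylic acid 13 (not isolated)
Conditions: KOH (10 equiv), aq. DMSO, 100 °C, Ar; then 1 M H2SO4 to pH 1, 70 °C
Reagents that add atoms: none
Why: Saponification of the crowded salicylate by poorly solvated hydroxide is followed by acid-promoted protodecarboxylation, which is easy because B2 lies ortho/para to three oxygen donors and is readily ipso-protonated, and aryl methyl and diaryl ethers are inert to both media.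

**Step 9**
Reactants: 14 3,5-dimethoxy-2,4-bis(3,4,5-trimethoxyphenoxy)phenol; 4 methyl 4-chloroacetoacetate
Product: 15 methyl 4-[3,5-dimethoxy-2,4-bis(3,4,5-trimethoxyphenoxy)phenoxy]-3-oxobutanoate
Conditions: NaH (2.5 equiv), 4 (1.3 equiv), THF/DMF, 0 → 60 °C; then cold 1 M HCl
Reagents that add atoms: none
Why: This is the Williamson ether synthesis of step 2 applied to the single free phenol, which after loss of the ester is unchelated, has one open ortho position and is an electron-rich, good nucleophile.

**Step 10**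
Reactants: 15 methyl 4-[3,5-dimethoxy-2,4-bis(3,4,5-trimethoxyphenoxy)phenoxy]-3-oxobutanoate
Product: 17 4-[3,5-dimethoxy-2,4-bis(3,4,5-trimethoxyphenoxy)phenoxy]-1-methoxy-1,3-bis(trimethylsilyloxy)buta-1,3-diene, via mono(silyl enol ether) 16 (not isolated)
Conditions: Me3SiOTf (2.3 equiv), Et3N (3 equiv), Et2O, 0 °C → rt; pentane/Et2O extraction, evaporation in vacuo
Reagents that add atoms: trimethylsilyl trifluoromethanesulfonate, C[Si](C)(C)OS(=O)(=O)C(F)(F)F
Why: The soft enolisation of step 5 applies unchanged, and the excess amine keeps the medium basic so the keto ester cannot cyclodehydrate onto B2.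

**Step 11**
Reactants: 17 4-[3,5-dimethoxy-2,4-bis(3,4,5-trimethoxyphenoxy)phenoxy]-1-methoxy-1,3-bis(trimethylsilyloxy)buta-1,3-diene; 18 methyl malonyl chloride (methyl 3-chloro-3-oxopropanoate)
Product: 20 methyl 3-[3,5-dimethoxy-2,4-bis(3,4,5-trimethoxyphenoxy)phenoxy]-2,4,6-trihydroxybenzoate, via symmetric diketo diester 19 (not isolated)
Conditions: CH2Cl2, −78 → 20 °C; then NaOMe (6 equiv), MeOH, 0 °C → reflux; 1 M HCl
Reagents that add atoms: none
Why: γ-C-acylation of the 4-aryloxy-1,3-bis(silyloxy)diene by methyl malonyl chloride and 6-(enolexo)-exo-trig Claisen cyclisation repeat step 6, and because 19 is symmetric either terminal methylene closing onto the opposite ester gives the same ring A, with the ether oxygen flanked by two hydroxyls and para to the third.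

**Step 12**
Reactants: 20 methyl 3-[3,5-dimethoxy-2,4-bis(3,4,5-trimethoxyphenoxy)phenoxy]-2,4,6-trihydroxybenzoate
Product: 22 2-[3,5-dimethoxy-2,4-bis(3,4,5-trimethoxyphenoxy)phenoxy]benzene-1,3,5-triol, via carboxylic acid 21 (not isolated)
Conditions: KOH (10 equiv), degassed aq. DMSO, 90 °C, Ar; then 1 M H2SO4 to pH 1, 60 °C
Reagents that add atoms: none
Why: A phloroglucinol carboxylate behaves through its keto tautomer as a β-keto ester, so saponification followed by acidification leads to ready decarboxylation, as in the classical malonate route to phloroglucinol.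

**Step 13**
Reactants: 22 2-[3,5-dimethoxy-2,4-bis(3,4,5-trimethoxyphenoxy)phenoxy]benzene-1,3,5-triol
Product: 23 2-[3,5-dihydroxy-2,4-bis(3,4,5-trihydroxyphenoxy)phenoxy]benzene-1,3,5-triol (CNP0304743.0)
Conditions: BBr3 (20 equiv), CH2Cl2, −78 °C → rt, Ar; H2O, 0 °C; degassed solvents for isolation
Reagents that add atoms: none
Why: In this Lewis acid mediated aryl methyl ether cleavage bromide attacks the methyl carbon of each boron-complexed methoxy group, while the three diaryl ether linkages offer no sp3 carbon and survive.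

**Compound list**
1 | 3,4,5-trimethoxyphenol | COc1cc(O)cc(OC)c1OC | starting material
2 | dimethyl bromomalonate | COC(=O)C(Br)C(=O)OC | starting material
3 | dimethyl 2-(3,4,5-trimethoxyphenoxy)malonate | COC(=O)C(Oc1cc(OC)c(OC)c(OC)c1)C(=O)OC | intermediate
4 | methyl 4-chloroacetoacetate | COC(=O)CC(=O)CCl | starting material
5 | methyl 3-oxo-4-(3,4,5-trimethoxyphenoxy)butanoate | COC(=O)CC(=O)COc1cc(OC)c(OC)c(OC)c1 | intermediate
6 | 3-methoxy-3-oxo-2-(3,4,5-trimethoxyphenoxy)propanoic acid (racemic) | COC(=O)C(Oc1cc(OC)c(OC)c(OC)c1)C(=O)O | intermediate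
7 | methyl 3-chloro-3-oxo-2-(3,4,5-trimethoxyphenoxy)propanoate (racemic) | COC(=O)C(Oc1cc(OC)c(OC)c(OC)c1)C(=O)Cl | intermediate
8 | methyl 3-(trimethylsilyloxy)-4-(3,4,5-trimethoxyphenoxy)but-2-enoate (E/Z) | COC(=O)C=C(O[Si](C)(C)C)COc1cc(OC)c(OC)c(OC)c1 | intermediate
9 | 1-methoxy-1,3-bis(trimethylsilyloxy)-4-(3,4,5-trimethoxyphenoxy)buta-1,3-diene (E/Z) | COC(O[Si](C)(C)C)=CC(O[Si](C)(C)C)=COc1cc(OC)c(OC)c(OC)c1 | intermediate
10 | dimethyl 3,5-dioxo-2,4-bis(3,4,5-trimethoxyphenoxy)heptanedioate (stereoisomer mixture) | COC(=O)CC(=O)C(Oc1cc(OC)c(OC)c(OC)c1)C(=O)C(Oc1cc(OC)c(OC)c(OC)c1)C(=O)OC | intermediate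
11 | methyl 2,4,6-trihydroxy-3,5-bis(3,4,5-trimethoxyphenoxy)benzoate | COC(=O)c1c(O)c(Oc2cc(OC)c(OC)c(OC)c2)c(O)c(Oc2cc(OC)c(OC)c(OC)c2)c1O | intermediate
12 | methyl 2-hydroxy-4,6-dimethoxy-3,5-bis(3,4,5-trimethoxyphenoxy)benzoate | COC(=O)c1c(O)c(Oc2cc(OC)c(OC)c(OC)c2)c(OC)c(Oc2cc(OC)c(OC)c(OC)c2)c1OC | intermediate
13 | 2-hydroxy-4,6-dimethoxy-3,5-bis(3,4,5-trimethoxyphenoxy)benzoic acid | OC(=O)c1c(O)c(Oc2cc(OC)c(OC)c(OC)c2)c(OC)c(Oc2cc(OC)c(OC)c(OC)c2)c1OC | intermediate
14 | 3,5-dimethoxy-2,4-bis(3,4,5-trimethoxyphenoxy)phenol | COc1cc(O)c(Oc2cc(OC)c(OC)c(OC)c2)c(OC)c1Oc1cc(OC)c(OC)c(OC)c1 | intermediate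
15 | methyl 4-[3,5-dimethoxy-2,4-bis(3,4,5-trimethoxyphenoxy)phenoxy]-3-oxobutanoate | COC(=O)CC(=O)COc1cc(OC)c(Oc2cc(OC)c(OC)c(OC)c2)c(OC)c1Oc1cc(OC)c(OC)c(OC)c1 | intermediate
16 | methyl 4-[3,5-dimethoxy-2,4-bis(3,4,5-trimethoxyphenoxy)phenoxy]-3-(trimethylsilyloxy)but-2-enoate (E/Z) | COC(=O)C=C(O[Si](C)(C)C)COc1cc(OC)c(Oc2cc(OC)c(OC)c(OC)c2)c(OC)c1Oc1cc(OC)c(OC)c(OC)c1 | intermediate
17 | 4-[3,5-dimethoxy-2,4-bis(3,4,5-trimethoxyphenoxy)phenoxy]-1-methoxy-1,3-bis(trimethylsilyloxy)buta-1,3-diene (E/Z) | COC(O[Si](C)(C)C)=CC(O[Si](C)(C)C)=COc1cc(OC)c(Oc2cc(OC)c(OC)c(OC)c2)c(OC)c1Oc1cc(OC)c(OC)c(OC)c1 | intermediate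
18 | methyl malonyl chloride | COC(=O)CC(=O)Cl | starting material
19 | dimethyl 4-[3,5-dimethoxy-2,4-bis(3,4,5-trimethoxyphenoxy)phenoxy]-3,5-dioxoheptanedioate | COC(=O)CC(=O)C(Oc1cc(OC)c(Oc2cc(OC)c(OC)c(OC)c2)c(OC)c1Oc1cc(OC)c(OC)c(OC)c1)C(=O)CC(=O)OC | intermediate
20 | methyl 3-[3,5-dimethoxy-2,4-bis(3,4,5-trimethoxyphenoxy)phenoxy]-2,4,6-trihydroxybenzoate | COC(=O)c1c(O)cc(O)c(Oc2cc(OC)c(Oc3cc(OC)c(OC)c(OC)c3)c(OC)c2Oc2cc(OC)c(OC)c(OC)c2)c1O | intermediate
21 | 3-[3,5-dimethoxy-2,4-bis(3,4,5-trimethoxyphenoxy)phenoxy]-2,4,6-trihydroxybenzoic acid | OC(=O)c1c(O)cc(O)c(Oc2cc(OC)c(Oc3cc(OC)c(OC)c(OC)c3)c(OC)c2Oc2cc(OC)c(OC)c(OC)c2)c1O | intermediate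
22 | 2-[3,5-dimethoxy-2,4-bis(3,4,5-trimethoxyphenoxy)phenoxy]benzene-1,3,5-triol | Oc1cc(O)c(Oc2cc(OC)c(Oc3cc(OC)c(OC)c(OC)c3)c(OC)c2Oc2cc(OC)c(OC)c(OC)c2)c(O)c1 | intermediate
23 | 2-[3,5-dihydroxy-2,4-bis(3,4,5-trihydroxyphenoxy)phenoxy]benzene-1,3,5-triol | Oc1cc(O)c(Oc2cc(O)c(Oc3cc(O)c(O)c(O)c3)c(O)c2Oc2cc(O)c(O)c(O)c2)c(O)c1 | target

**Total step count:** 13
**Longest linear sequence:** 11 steps (1, 3, 4, 6, 7, 8, 9, 10, 11, 12, 13)

**Steps most likely to fail**

Step 6. Three things may go wrong.
- The acid chloride may lose HCl to a ketene and oligomerise.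
- Acylation may drift from the hindered, oxygen-bearing C4 to oxygen or to C2.
- In the second stage, methoxide may fragment the 1,3-diketone by retro-Claisen cleavage faster than the ring closes.

The fallback sets out from 1 and takes ring B from an aromatic precursor. Commercial methyl 2,4,6-trimethoxybenzoate is iodinated twice (NIS, cat. CF3CO2H, MeCN) to methyl 3,5-diiodo-2,4,6-trimethoxybenzoate F1. A double Ullmann-type diaryl ether coupling with 1 (CuI, picolinic acid, K3PO4, DMSO, 100 °C) gives methyl 2,4,6-trimethoxy-3,5-bis(3,4,5-trimethoxyphenoxy)benzoate F2. BCl3 (1.1 equiv, CH2Cl2, −78 → 0 °C) then removes, by chelation to the ester carbonyl, one of the two equivalent methyl ethers next to it. The route is rejoined at 12.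

Step 11. The failure modes of step 6 recur, now with a much bulkier aryloxy group on the nucleophilic carbon. In addition, acid-induced cyclodehydration of the aryloxy ketone onto B2 may occur if the mixture turns acidic before methoxide is added.

The fallback sets out from 14 and attaches ring A as a ready-made arene. Ullmann-type coupling of 14 with commercial 2-iodo-1,3,5-trimethoxybenzene (CuI, picolinic acid, K3PO4, DMSO, 100 °C) gives 2-[3,5-dimethoxy-2,4-bis(3,4,5-trimethoxyphenoxy)phenoxy]-1,3,5-trimethoxybenzene F3. Cleavage of all eleven methyl ethers with BBr3 under the conditions of step 13 brings the route back at 23, and steps 9 to 12 are bypassed.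

Step 13. Cleavage of the eight ethers may stay incomplete, and the pyrogallol rings may be lost to air oxidation during quench and chromatography.

The fallback sets out from 22 and changes the isolation strategy to a protected form. After the BBr3 treatment the crude polyphenol is not purified but acetylated at once (Ac2O, pyridine, Ar) to the target undecaacetate F4. This is stable on silica, so partly methylated material can be separated from it. Acid-catalysed methanolysis (HCl generated from AcCl in degassed MeOH, 40 °C) then releases 23 under non-oxidising conditions.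

**Further compounds**
F1 | step 6 | methyl 3,5-diiodo-2,4,6-trimethoxybenzoate | COC(=O)c1c(OC)c(I)c(OC)c(I)c1OC
F2 | step 6 | methyl 2,4,6-trimethoxy-3,5-bis(3,4,5-trimethoxyphenoxy)benzoate | COC(=O)c1c(OC)c(Oc2cc(OC)c(OC)c(OC)c2)c(OC)c(Oc2cc(OC)c(OC)c(OC)c2)c1OC
F3 | step 11 | 2-[3,5-dimethoxy-2,4-bis(3,4,5-trimethoxyphenoxy)phenoxy]-1,3,5-trimethoxybenzene | COc1cc(OC)c(Oc2cc(OC)c(Oc3cc(OC)c(OC)c(OC)c3)c(OC)c2Oc2cc(OC)c(OC)c(OC)c2)c(OC)c1
F4 | step 13 | target undecaacetate | CC(=O)Oc1cc(OC(C)=O)c(Oc2cc(OC(C)=O)c(Oc3cc(OC(C)=O)c(OC(C)=O)c(OC(C)=O)c3)c(OC(C)=O)c2Oc2cc(OC(C)=O)c(OC(C)=O)c(OC(C)=O)c2)c(OC(C)=O)c1
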